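Remark on the chemistry: the target has no stereocentre and, once the chain is saturated, no double-bond geometry, so the SMILES defines it completely. Atom labels used below: ring A carbons A1–A6 (A1 ether oxygen, A3 hydroxyl, A5 chain), ring B carbons B1–B6 (B1 ether oxygen, B2 and B4 hydroxyl, B6 chain), chain carbons C1 (on B6) to C14 (on A5).

## Analysis of the target

Compound 18 is a 20-membered macrocyclic diaryl ether. Ring A and ring B are joined by one oxygen between A1 and B1 and by an unbranched saturated chain of fourteen carbons from B6 (C1) to A5 (C14). Ring A is bridged meta (A1, A5) and ring B ortho (B1, B6). There is no stereocentre and no alkene, so no spatial relationship has to be controlled. The sensitive groups are the three phenols at A3, B2 and B4. Ring B carries oxygen at B1, B2 and B4 and is easily oxidised once its phenols are free, so the hydroxyls should be unmasked in the last step. Two things make the synthesis hard. The ether oxygen on B1 sits between the oxygenated B2 and the chain-bearing B6, so the diaryl ether is hindered on the ring B side. The large ring must also be closed across a chain that offers no functional group. The strategy rests on that chain: because C1–C14 is plain polymethylene, C4–C7 can be a 1,3-diyne and C13–C14 an arylalkyne during assembly, and one hydrogenation erases both. The C5–C6 bond can therefore be made from two terminal alkynes, and the chain divides into a five-carbon arm on B6 and a nine-carbon arm on A5.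

## Retrosynthetic reasoning

**18 back to 17 (three O–CH3 bonds).** The phenols are carried as methyl ethers. They come with the commercial arenes 1 and 11, they survive base, copper, palladium, fluoride and hydrogenation, and they keep ring B from being oxidised. The forward reaction must cleave three aryl methyl ethers without touching the diaryl ether, which a boron Lewis acid can do.

**17 back to 16 (hydrogens on C4–C7 and C13–C14).** The saturated chain of 17 has no handle, so unsaturation is written back in at C4≡C5, C6≡C7 and C13≡C14. This costs one hydrogenation in the forward sense, and no selectivity is needed because everything reducible is meant to be reduced.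

**16 back to 15 (C5–C6, the key cut).** The bond between the two alkyne units is cut to give the open bis-terminal alkyne 15. It is chosen because two identical functions form it and no heteroatom or extra carbon is left behind. It also places the cut so that the long arm is exactly the nine carbons of commercial 13, and it leaves CH2 spacers on both sides of the rigid diyne (C1–C3 and C8–C12). The forward reaction must couple the two alkyne ends within one molecule and not between molecules.

**15 back to 14 (C5–Si).** The alkyne of the ring B arm is carried with a triisopropylsilyl cap. The cap keeps this alkyne out of the copper and palladium steps that come before, and fluoride removes it cleanly.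

**14 back to 12 and 13 (A5–C14).** The arylalkyne bond is cut to the aryl bromide 12 and the symmetric diyne 13. A Sonogashira coupling installs the whole nine-carbon arm in one step, and an excess of 13 ensures that only one end reacts. The extra unsaturation at C13–C14 is removed by the final hydrogenation.

**12 back to 10 and 11 (O–A1).** The diaryl ether is cut on the ring A side. B1 is electron-rich and flanked on both sides, so ring B is the poor electrophile and must be the phenol. The symmetric dibromide 11 gives one bromine to the ether and keeps the other for the Sonogashira step. The forward coupling must tolerate a doubly ortho-substituted phenol.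

**10 back to 8 and 6 (B1–O, then B1–CHO).** The phenol oxygen is traced to a formyl group (Dakin-type oxidation), and the formyl group to electrophilic formylation of 6. In 6 the position ortho to the chain and para to a methoxy group is the reactive one, and this places oxygen exactly at B1 between B2–OMe and B6.

**6 back to 3 and 4 (C3–C4), then 3 to 2 to 1.** The arm is completed by alkylating the acetylide of 4 with iodide 3, which comes from the commercial acid 1 by reduction and iodination. The arm is finished before the phenol is revealed, for two reasons. A carboxylic ester three carbons from a free phenoxide would invite lactonisation under the basic ether coupling. An acetylide displacement carried out later, on a molecule that already bears a free terminal alkyne, would allow that alkyne to be alkylated as well.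

## Alternatives that were turned down

**Alternative 1: ring A assembled by benzannulation on the ether oxygen.**
- Disconnection: ring A itself is taken apart across A2–A3 and A1–A6 (with A3–A4 re-formed), back to 3-(undec-10-en-1-yl)cyclobut-2-en-1-one A2 and the ring B aryl ethynyl ether A3. The macrocycle would be closed afterwards by olefin metathesis of the two terminal alkenes of the benzannulation product A1.
- Forward key step: heating A2 with A3 opens the cyclobutenone to a vinylketene. This adds the alkynyl ether in a [2+2] sense, the new cyclobutenone opens (four electrons), and the dienylketene closes (six electrons) and tautomerises to the phenol A1.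
- For: the hindered diaryl ether needs no C–O coupling, the 1,3,5 pattern of ring A is set regiospecifically, and the A3 hydroxyl emerges free. The later ring closure by metathesis is catalytic and reversible. On the macrocyclisation itself this alternative is probably stronger than an oxidative alkyne coupling.
- Against: both partners are costly. A3 needs the same ring B phenol as the chosen route and then a multistep conversion into an acid- and moisture-sensitive ynol ether. A2 needs a ketene cycloaddition and dehalogenation sequence. An aryloxyalkyne is a weaker ketenophile than an alkoxy- or siloxyalkyne, so higher temperatures are needed, and there the terminal alkenes of both partners can also intercept the vinylketene.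
- Comparison: the count ends well above eleven steps. The chosen route offers commercial sources for ring A and both arms and no thermally delicate intermediate.

**Alternative 2: late twofold C–H borylation and oxidation.**
- Disconnection: the C–O bonds at A3 and B4 are cut, back to a macrocycle A5 that lacks these two hydroxyls.
- Forward key step: iridium-catalysed borylation of A5 (B2pin2, [Ir(OMe)(cod)]2, 4,4'-di-tert-butyl-2,2'-bipyridine), then oxidation of both C–B bonds with KHSO5 in the same flask, to give the diol A4, which is the target with B2 still as its methyl ether.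
- For: the regiochemistry follows sterics and matches the target. A3 is the only ring A C–H not ortho to a substituent, and B4 is the only such position on ring B. On positional control this is as convincing as the formylation and Dakin pair of the chosen route. Ring B also stays less electron-rich, and so less fragile, for most of the synthesis.
- Against: the step does not address the actual difficulties, because A5 still needs the hindered diaryl ether and the 20-membered ring. Two borylations must both go to completion on electron-rich alkoxyarenes, which are slow substrates, and the small methoxy group at B2 gives only weak protection to B3–H. Incomplete or misplaced borylation would produce mixtures at the most valuable stage, and A4 still needs a demethylation.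
- Comparison: 1 and 11 already carry every oxygen in the right place, so late C–H oxidation adds steps instead of saving them.

**Alternative 3: anodic phenol coupling of a symmetric open-chain precursor.**
- Disconnection: the O–B1 bond is cut, back to the symmetric 5,5'-(tetradecane-1,14-diyl)bis(2,4,6-tribromobenzene-1,3-diol) A7.
- Forward key step: constant-current anodic oxidation of A7 (carbon anode, LiClO4 in MeOH) turns one ring into a phenoxonium ion. A hydroxyl oxygen of the other ring attacks it at the brominated carbon B1, closing the 20-membered ring as the bromo quinol ether A6. Reductive removal of all bromines would then restore ring B and give 18.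
- For: A7 can be built in two directions at once, needs no protecting groups, and forms the diaryl ether and the macrocycle in one step. On step count this is the strongest of the four plans and could undercut eleven steps.
- Against: the cation is generated in a nucleophilic solvent and must be captured by a remote oxygen at the end of a floppy C14 chain with nothing to preorganise it, so solvent capture and intermolecular coupling are favoured. Attack can also occur at B3 between the two hydroxyls instead of at B1 or its mirror position. The product A6 still has an oxidisable tribromoresorcinol ring, so over-oxidation is likely. Six bromines must be introduced and removed.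
- Comparison: in the chosen route the ring closure has only one competing process, intermolecular coupling of the same two groups, and the rate of addition controls it. The regiochemistry of both rings is fixed long before the ring is closed.

Key step: step 9

## Route

Step 1
Reactants: 1 3-(3,5-dimethoxyphenyl)propanoic acid
Product: 2 3-(3,5-dimethoxyphenyl)propan-1-ol
Conditions: LiAlH4, THF, 0 °C → reflux; H2O/NaOH work-up
Reagents that add atoms: none
Why: Hydride reduction of a carboxylic acid to the primary alcohol; the aryl methyl ethers are inert to LiAlH4.

Step 2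
Reactants: 2 3-(3,5-dimethoxyphenyl)propan-1-ol
Product: 3 1-(3-iodopropyl)-3,5-dimethoxybenzene
Conditions: I2, PPh3, imidazole, CH2Cl2, 0 °C → rt
Reagents that add atoms: iodine II
Why: Appel-type iodination; the alkoxyphosphonium intermediate is displaced by iodide in an SN2 step at the unhindered primary carbon.

Step 3
Reactants: 3 1-(3-iodopropyl)-3,5-dimethoxybenzene; 4 ethynyltri(propan-2-yl)silane
Product: 6 [5-(3,5-dimethoxyphenyl)pent-1-yn-1-yl]tri(propan-2-yl)silane, via lithium silylacetylide 5 (not isolated)
Conditions: 4, n-BuLi, THF, −78 → 0 °C; then 3, DMPU, −78 °C → rt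
Reagents that add atoms: none
Why: SN2 alkylation of a lithium acetylide by a primary iodide in a dipolar cosolvent forms the C3–C4 bond and completes the five-carbon arm. The bulky silyl cap makes the alkyne a spectator in the copper and palladium steps ahead.

Step 4
Reactants: 6 [5-(3,5-dimethoxyphenyl)pent-1-yn-1-yl]tri(propan-2-yl)silane
Product: 8 2,4-dimethoxy-6-{5-[tri(propan-2-yl)silyl]pent-4-yn-1-yl}benzaldehyde, via aryl iminium chloride 7 (not isolated)
Conditions: POCl3, DMF, 0 → 60 °C; then ice/H2O
Reagents that add atoms: N,N-dimethylformamide CN(C)C=O; water O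
Why: Vilsmeier–Haack formylation; the chloroiminium ion should attack the ring carbon ortho to the chain (para to one methoxy, ortho to the other) in preference to the more crowded carbon between the two methoxy groups. The silylalkyne is far less nucleophilic than the dimethoxyarene and should not react.

Step 5
Reactants: 8 2,4-dimethoxy-6-{5-[tri(propan-2-yl)silyl]pent-4-yn-1-yl}benzaldehyde
Product: 10 2,4-dimethoxy-6-{5-[tri(propan-2-yl)silyl]pent-4-yn-1-yl}phenol, via aryl formate 9 (not isolated)
Conditions: mCPBA (1.1 equiv), CH2Cl2, 0 °C → rt; then Et3N, MeOH, rt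
Reagents that add atoms: 3-chloroperoxybenzoic acid O=C(OO)c1cccc(Cl)c1
Why: Baeyer–Villiger oxidation of an electron-rich benzaldehyde (Dakin-type): the aryl group with ortho and para methoxy donors migrates to oxygen, and the resulting formate is cleaved by mild methanolysis. The triisopropylsilyl alkyne is stable to the peracid at this temperature and to amine/methanol.

Step 6
Reactants: 10 2,4-dimethoxy-6-{5-[tri(propan-2-yl)silyl]pent-4-yn-1-yl}phenol; 11 1,3-dibromo-5-methoxybenzene
Product: 12 {5-[2-(3-bromo-5-methoxyphenoxy)-3,5-dimethoxyphenyl]pent-1-yn-1-yl}tri(propan-2-yl)silane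
Conditions: 11 (3 equiv), CuI (cat.), picolinic acid (cat.), K3PO4, DMSO, 90 °C, degassed
Reagents that add atoms: none
Why: Ullmann-type C–O coupling with a picolinate-ligated copper catalyst, a system suited to doubly ortho-substituted phenols. The excess of the symmetric dibromide favours monoarylation, and no ester, free alcohol or free alkyne is present to interfere.

Step 7
Reactants: 12 {5-[2-(3-bromo-5-methoxyphenoxy)-3,5-dimethoxyphenyl]pent-1-yn-1-yl}tri(propan-2-yl)silane; 13 nona-1,8-diyne
Product: 14 [5-(3,5-dimethoxy-2-{3-methoxy-5-(nona-1,8-diyn-1-yl)phenoxy}phenyl)pent-1-yn-1-yl]tri(propan-2-yl)silane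
Conditions: 13 (5 equiv), PdCl2(PPh3)2 (cat.), CuI (cat.), Et3N/THF, 65 °C, degassed
Reagents that add atoms: none
Why: Sonogashira coupling forms the A5–C14 bond. The excess of the symmetric diyne favours reaction at one end only, and the silyl-capped alkyne of the other arm cannot take part.

Step 8
Reactants: 14 [5-(3,5-dimethoxy-2-{3-methoxy-5-(nona-1,8-diyn-1-yl)phenoxy}phenyl)pent-1-yn-1-yl]tri(propan-2-yl)silane
Product: 15 1,5-dimethoxy-2-[3-methoxy-5-(nona-1,8-diyn-1-yl)phenoxy]-3-(pent-4-yn-1-yl)benzene
Conditions: TBAF, THF, 0 °C → rt
Reagents that add atoms: none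
Why: Fluoride-induced protodesilylation of the alkynylsilane frees the second terminal alkyne; nothing else in the molecule is fluoride-labile.

Step 9
Reactants: 15 1,5-dimethoxy-2-[3-methoxy-5-(nona-1,8-diyn-1-yl)phenoxy]-3-(pent-4-yn-1-yl)benzene
Product: 16 1^5,3^4,3^6-trimethoxy-2-oxa-1(1,3),3(1,2)-dibenzenacycloheptadecaphane-7,9,16-triyne (macrocyclic triyne trimethyl ether: diyne C4≡C5–C6≡C7 and arylalkyne C13≡C14)
Conditions: Cu(OAc)2 (10 equiv), pyridine, 60 °C; 15 added by syringe pump over 20 h (about 1 mM final)
Reagents that add atoms: none
Why: This is the Eglinton variant of the Glaser coupling, the established way of closing cyclic 1,3-diynes from α,ω-diynes. Coordination of each terminal alkyne to copper in pyridine acidifies its C–H bond and gives copper acetylides at C5 and C6; two divalent copper centres each accept one electron from the bridged bis-acetylide and the C5–C6 bond forms, leaving CuOAc and acetic acid (held as its pyridinium salt). The 20-membered ring closes end to end by this C(sp)–C(sp) bond formation, with both triple bonds inside the ring. The six collinear atoms C3–C8 and the four collinear atoms A5–C12 are separated by the flexible segments C8–C12 and C1–C3 and by the diaryl ether hinge, so the rigid rods should fit without bending. No stereocentre is formed. The one selectivity required is ring closure over intermolecular coupling; it is secured by slow addition into a large excess of Cu(OAc)2, which keeps the stationary concentration of uncoupled 15 far below the final concentration. Chemoselectivity is built into the substrate: only the two terminal alkyne C–H bonds can be metalated, the internal alkyne C13≡C14 and the methyl ethers are inert, and there is no free phenol for divalent copper to oxidise.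

Step 10
Reactants: 16 1^5,3^4,3^6-trimethoxy-2-oxa-1(1,3),3(1,2)-dibenzenacycloheptadecaphane-7,9,16-triyne
Product: 17 1^5,3^4,3^6-trimethoxy-2-oxa-1(1,3),3(1,2)-dibenzenacycloheptadecaphane (saturated macrocycle trimethyl ether)
Conditions: H2 (1 atm), 10% Pd/C, EtOAc/EtOH, rt
Reagents that add atoms: none
Why: Heterogeneous catalytic hydrogenation takes all three triple bonds to CH2–CH2. The diaryl ether and the methyl ethers are not hydrogenolysed under these mild conditions.

Step 11
Reactants: 17 1^5,3^4,3^6-trimethoxy-2-oxa-1(1,3),3(1,2)-dibenzenacycloheptadecaphane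
Product: 18 2-oxa-1(1,3),3(1,2)-dibenzenacycloheptadecaphane-1^5,3^4,3^6-triol (target CNP0173380.0: hydroxyls at A3, B2 and B4)
Conditions: BBr3, CH2Cl2, −78 °C → rt; then H2O
Reagents that add atoms: none
Why: Lewis-acid ether cleavage: boron coordinates each methoxy oxygen and bromide attacks the methyl carbon in an SN2 step. The diaryl ether has no sp3 carbon on oxygen and is not cleaved.

## Compound list

1 | 3-(3,5-dimethoxyphenyl)propanoic acid | COc1cc(CCC(=O)O)cc(OC)c1 | starting material
2 | 3-(3,5-dimethoxyphenyl)propan-1-ol | COc1cc(CCCO)cc(OC)c1 | intermediate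
3 | 1-(3-iodopropyl)-3,5-dimethoxybenzene | COc1cc(CCCI)cc(OC)c1 | intermediate
4 | ethynyltri(propan-2-yl)silane | C#C[Si](C(C)C)(C(C)C)C(C)C | starting material
5 | lithium [tri(propan-2-yl)silyl]acetylide | [Li]C#C[Si](C(C)C)(C(C)C)C(C)C | intermediate
6 | [5-(3,5-dimethoxyphenyl)pent-1-yn-1-yl]tri(propan-2-yl)silane | COc1cc(CCCC#C[Si](C(C)C)(C(C)C)C(C)C)cc(OC)c1 | intermediate
7 | N-[(2,4-dimethoxy-6-{5-[tri(propan-2-yl)silyl]pent-4-yn-1-yl}phenyl)methylidene]-N-methylmethanaminium chloride | COc1cc(OC)c(C=[N+](C)C)c(CCCC#C[Si](C(C)C)(C(C)C)C(C)C)c1.[Cl-] | intermediate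
8 | 2,4-dimethoxy-6-{5-[tri(propan-2-yl)silyl]pent-4-yn-1-yl}benzaldehyde | COc1cc(OC)c(C=O)c(CCCC#C[Si](C(C)C)(C(C)C)C(C)C)c1 | intermediate
9 | 2,4-dimethoxy-6-{5-[tri(propan-2-yl)silyl]pent-4-yn-1-yl}phenyl formate | COc1cc(OC)c(OC=O)c(CCCC#C[Si](C(C)C)(C(C)C)C(C)C)c1 | intermediate
10 | 2,4-dimethoxy-6-{5-[tri(propan-2-yl)silyl]pent-4-yn-1-yl}phenol | COc1cc(OC)c(O)c(CCCC#C[Si](C(C)C)(C(C)C)C(C)C)c1 | intermediate
11 | 1,3-dibromo-5-methoxybenzene | COc1cc(Br)cc(Br)c1 | starting material
12 | {5-[2-(3-bromo-5-methoxyphenoxy)-3,5-dimethoxyphenyl]pent-1-yn-1-yl}tri(propan-2-yl)silane | COc1cc(Br)cc(Oc2c(OC)cc(OC)cc2CCCC#C[Si](C(C)C)(C(C)C)C(C)C)c1 | intermediate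
13 | nona-1,8-diyne | C#CCCCCCC#C | starting material
14 | [5-(3,5-dimethoxy-2-{3-methoxy-5-(nona-1,8-diyn-1-yl)phenoxy}phenyl)pent-1-yn-1-yl]tri(propan-2-yl)silane | COc1cc(C#CCCCCCC#C)cc(Oc2c(OC)cc(OC)cc2CCCC#C[Si](C(C)C)(C(C)C)C(C)C)c1 | intermediate
15 | 1,5-dimethoxy-2-[3-methoxy-5-(nona-1,8-diyn-1-yl)phenoxy]-3-(pent-4-yn-1-yl)benzene | COc1cc(C#CCCCCCC#C)cc(Oc2c(OC)cc(OC)cc2CCCC#C)c1 | intermediate
16 | 1^5,3^4,3^6-trimethoxy-2-oxa-1(1,3),3(1,2)-dibenzenacycloheptadecaphane-7,9,16-triyne | COc1cc2cc(c1)Oc1c(OC)cc(OC)cc1CCCC#CC#CCCCCCC#C2 | intermediate
17 | 1^5,3^4,3^6-trimethoxy-2-oxa-1(1,3),3(1,2)-dibenzenacycloheptadecaphane | COc1cc2cc(c1)Oc1c(OC)cc(OC)cc1CCCCCCCCCCCCCC2 | intermediate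
18 | 2-oxa-1(1,3),3(1,2)-dibenzenacycloheptadecaphane-1^5,3^4,3^6-triol | Oc1cc2cc(c1)Oc1c(O)cc(O)cc1CCCCCCCCCCCCCC2 | target

## Step count and risk

Total step count: 11. Longest linear sequence: 11 steps (1 to 18); compounds 4, 11 and 13 enter as commercial reagents.

**Step 9 (key step).** The most likely failure is intermolecular coupling outrunning ring closure, which would build cyclic dimers and linear oligomers. The two alkyne ends sit on long, freely rotating arms and nothing in 15 preorganises them.
Fallback, from 12 back to 17, closes the ring by reversible olefin metathesis, in which oligomers can still be converted into the monomeric ring. Desilylation of 12 with TBAF would give 1-bromo-3-[2,4-dimethoxy-6-(pent-4-yn-1-yl)phenoxy]-5-methoxybenzene F1. Semihydrogenation over Pd/CaCO3 poisoned with Pb(OAc)2 and quinoline would give 1-bromo-3-[2,4-dimethoxy-6-(pent-4-en-1-yl)phenoxy]-5-methoxybenzene F2. Negishi coupling of F2 with undec-10-en-1-ylzinc bromide F3 (from 11-bromoundec-1-ene and Zn) under Pd(OAc)2/SPhos would give the diene 1,5-dimethoxy-2-[3-methoxy-5-(undec-10-en-1-yl)phenoxy]-3-(pent-4-en-1-yl)benzene F4. Ring-closing metathesis with second-generation Grubbs catalyst at high dilution in CH2Cl2 would give the macrocyclic alkene 1^5,3^4,3^6-trimethoxy-2-oxa-1(1,3),3(1,2)-dibenzenacycloheptadecaphan-7-ene F5 as a mixture of double-bond isomers. Hydrogenation of F5 over Pd/C returns to 17.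

**Step 4.** The risk is poor regioselectivity of the electrophilic attack: formylation at the carbon between the two methoxy groups would place the later ether oxygen wrongly. The outcome rests on a steric preference only.
Fallback, from 1 back to 12, fixes the position by an intramolecular acylation that can only reach the carbon ortho to the chain. Cyclisation of 1 in polyphosphoric acid would give 5,7-dimethoxy-2,3-dihydro-1H-inden-1-one F6. Baeyer–Villiger oxidation (mCPBA, CF3CO2H cat.) with migration of the electron-rich aryl group would give 6,8-dimethoxychroman-2-one F7. LiAlH4 would open the lactone to 2-(3-hydroxypropyl)-4,6-dimethoxyphenol F8. Phenol-selective coupling with 11 under the conditions of step 6 would give 3-[2-(3-bromo-5-methoxyphenoxy)-3,5-dimethoxyphenyl]propan-1-ol F9. I2/PPh3/imidazole would give 1-bromo-3-[2-(3-iodopropyl)-4,6-dimethoxyphenoxy]-5-methoxybenzene F10, and alkylation of acetylide 5 with F10 gives 12.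

**Step 6.** The risks are slow C–O bond formation at a phenoxide flanked by a methoxy group and the chain, oxidative degradation of the electron-rich phenol by copper and traces of air, and a second arylation at the remaining bromide.
Fallback, from 10 back to 12, is a metal-free arylation by ligand coupling at trivalent iodine. (3-Bromo-5-methoxyphenyl)(2,4,6-trimethoxyphenyl)iodonium 4-methylbenzenesulfonate F11 would be made in one flask from 1-bromo-3-iodo-5-methoxybenzene (mCPBA, TsOH, then 1,3,5-trimethoxybenzene). It should transfer its less electron-rich aryl group to the potassium phenoxide of 10 (K2CO3, MeCN, rt to 40 °C) and give 12 directly.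

**Step 7.** The risks are coupling at both ends of the diyne, copper-mediated oxidative homocoupling of the diyne, and sluggish oxidative addition of the oxygenated aryl bromide.
Fallback, from 12 and 13 back to 15, uses a diyne with one end blocked. Monosilylation of 13 (n-BuLi, 1 equiv, then Me3SiCl) would give trimethyl(nona-1,8-diyn-1-yl)silane F12. Sonogashira coupling of F12 with 12 would give [5-(3,5-dimethoxy-2-{3-methoxy-5-[9-(trimethylsilyl)nona-1,8-diyn-1-yl]phenoxy}phenyl)pent-1-yn-1-yl]tri(propan-2-yl)silane F13. TBAF would remove both silyl groups at once and give 15.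

## Further compounds

F1 | step 9 | 1-bromo-3-[2,4-dimethoxy-6-(pent-4-yn-1-yl)phenoxy]-5-methoxybenzene | COc1cc(Br)cc(Oc2c(OC)cc(OC)cc2CCCC#C)c1
F2 | step 9 | 1-bromo-3-[2,4-dimethoxy-6-(pent-4-en-1-yl)phenoxy]-5-methoxybenzene | COc1cc(Br)cc(Oc2c(OC)cc(OC)cc2CCCC=C)c1
F3 | step 9 | undec-10-en-1-ylzinc bromide | C=CCCCCCCCCC[Zn]Br
F4 | step 9 | 1,5-dimethoxy-2-[3-methoxy-5-(undec-10-en-1-yl)phenoxy]-3-(pent-4-en-1-yl)benzene | COc1cc(CCCCCCCCCC=C)cc(Oc2c(OC)cc(OC)cc2CCCC=C)c1
F5 | step 9 | 1^5,3^4,3^6-trimethoxy-2-oxa-1(1,3),3(1,2)-dibenzenacycloheptadecaphan-7-ene (mixture of double-bond isomers) | COc1cc2cc(c1)Oc1c(OC)cc(OC)cc1CCCC=CCCCCCCCCC2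
F6 | step 4 | 5,7-dimethoxy-2,3-dihydro-1H-inden-1-one | COc1cc2CCC(=O)c2c(OC)c1
F7 | step 4 | 6,8-dimethoxychroman-2-one | COc1cc2CCC(=O)Oc2c(OC)c1
F8 | step 4 | 2-(3-hydroxypropyl)-4,6-dimethoxyphenol | COc1cc(CCCO)c(O)c(OC)c1
F9 | step 4 | 3-[2-(3-bromo-5-methoxyphenoxy)-3,5-dimethoxyphenyl]propan-1-ol | COc1cc(Br)cc(Oc2c(OC)cc(OC)cc2CCCO)c1
F10 | step 4 | 1-bromo-3-[2-(3-iodopropyl)-4,6-dimethoxyphenoxy]-5-methoxybenzene | COc1cc(Br)cc(Oc2c(OC)cc(OC)cc2CCCI)c1
F11 | step 6 | (3-bromo-5-methoxyphenyl)(2,4,6-trimethoxyphenyl)iodonium 4-methylbenzenesulfonate | COc1cc(Br)cc([I+]c2c(OC)cc(OC)cc2OC)c1.Cc1ccc(cc1)S(=O)(=O)[O-]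
F12 | step 7 | trimethyl(nona-1,8-diyn-1-yl)silane | C#CCCCCCC#C[Si](C)(C)C
F13 | step 7 | [5-(3,5-dimethoxy-2-{3-methoxy-5-[9-(trimethylsilyl)nona-1,8-diyn-1-yl]phenoxy}phenyl)pent-1-yn-1-yl]tri(propan-2-yl)silane | COc1cc(C#CCCCCCC#C[Si](C)(C)C)cc(Oc2c(OC)cc(OC)cc2CCCC#C[Si](C(C)C)(C(C)C)C(C)C)c1
A1 | alternative 1 | 3-[2,4-dimethoxy-6-(pent-4-en-1-yl)phenoxy]-5-(undec-10-en-1-yl)phenol | C=CCCCCCCCCCc1cc(O)cc(Oc2c(OC)cc(OC)cc2CCCC=C)c1
A2 | alternative 1 | 3-(undec-10-en-1-yl)cyclobut-2-en-1-one | C=CCCCCCCCCCC1=CC(=O)C1
A3 | alternative 1 | 2-(ethynyloxy)-1,5-dimethoxy-3-(pent-4-en-1-yl)benzene | C#COc1c(OC)cc(OC)cc1CCCC=C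
A4 | alternative 2 | 3^6-methoxy-2-oxa-1(1,3),3(1,2)-dibenzenacycloheptadecaphane-1^5,3^4-diol | COc1cc(O)cc2c1Oc1cc(O)cc(c1)CCCCCCCCCCCCCC2
A5 | alternative 2 | 3^6-methoxy-2-oxa-1(1,3),3(1,2)-dibenzenacycloheptadecaphane | COc1cccc2c1Oc1cccc(c1)CCCCCCCCCCCCCC2
A6 | alternative 3 | macrocyclic 4-aryloxy-4-bromo-3-hydroxycyclohexa-2,5-dienone (hexabromo quinol ether, racemic at B1) | Oc1c(Br)c2c(Br)c(c1Br)OC1(Br)C(O)=C(Br)C(=O)C(Br)=C1CCCCCCCCCCCCCC2
A7 | alternative 3 | 5,5'-(tetradecane-1,14-diyl)bis(2,4,6-tribromobenzene-1,3-diol) | Oc1c(Br)c(O)c(Br)c(CCCCCCCCCCCCCCc2c(Br)c(O)c(Br)c(O)c2Br)c1Br
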